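I decided to reckon this flask by G, not by D, and to aim at how little Q stands at the end.

| setting | violet | blue | ochre | flask |
|---|---|---|---|---|
| D | 1.5 M | 1.5 M | 2.2 M | 1.5 M |
| G | 1 mM | 2.2 mM | 1.5 mM | 1.5 mM |
| remark | run made earlier | run made earlier | run made earlier |  |
| time |  |  |  | 25 h |

- violet (time / h: J / %, Q / %): 2.00: 11, 3; 4.00: 21, 5; 6.00: 25, 6; 8.00: 32, 2; 10.0: 36, 2; 12.0: 32, 5; 15.0: 35, 1
- blue (time / h: J / %, Q / %): 2.00: 25, 9; 4.00: 39, 9; 6.00: 40, 3; 8.00: 46, 4; 10.0: 44, 0; 12.0: 46, 0; 15.0: 49, 1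
- ochre (time / h: J / %, Q / %): 1.33: 15, 7; 4.00: 26, 2; 8.00: 34, 0; 10.0: 39, 3; 15.0: 43, 3

(each reading ± 2 percentage points)

- ratio of J to Q at 8.0 min
- ratio of J to Q at 2.0 h
- ratio of J to Q at 25 h
- which of J and Q there is more of at 25 h



Let κ be the J plus Q of the first reading, as a fraction of the D charged, divided by that reading's time and the G charged. Violet gives 70.0 L mol⁻¹ h⁻¹ and blue 77.3 L mol⁻¹ h⁻¹, although blue holds more G, so the rate looks first order in G. Ochre, richer in D, gives 110 L mol⁻¹ h⁻¹, which is higher. The readings did not establish a first-order fall of D, and ochre's higher κ speaks against it. I still assumed a pseudo-first-order fall as a rough working choice, with G as the constant, and pooled the runs to κ = 83.4 L mol⁻¹ h⁻¹.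

For the flask, N = 2.88 is κ times G times the time from 2.0 h to 25 h: the count of e-foldings of what feeds Q. I took Q to follow its feed. Violet and blue average 6.00 % Q at 2.0 h, so e^−N leaves 0.338 %. The last J readings average 42.3 %, so my ratio was 125, with J ahead. One number was not enough: violet's κ gives 79.0 and ochre's 317. The first reading lies at 1.33 h, so I committed to nothing at 8.0 min.

The forecast gave 0.15 at 8.0 min, 3 at 2.0 h and 40 at 25 h, with J ahead, and called the last ratio “large and poorly bounded”.

    D ⇌ L, settled at all times (K = 0.590)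
    D + G → G + Q (k = 96.0 L mol⁻¹ h⁻¹)
    G + L → G + J (k = 240 L mol⁻¹ h⁻¹)
    2 D → E (k = 0.100 L mol⁻¹ h⁻¹)
    Q → X (k = 0.680 h⁻¹)
    D ⇌ Z (K = 0.620, k = 0.0900 h⁻¹)

The flask gave 1.54, 2.92 and 233, with J at 47.3 % and Q at 0.203 %. My Q stood 1.66 times the flask's. For the neighbour flask with 9.0 × 10⁻⁴ M of G, N = 1.73; scaling Q at 2.0 h by G gives 0.641 %, which is 1.82 times its simulated 0.353 %. In the flask, Q's half-life by the turning into X is 1.0 h, shorter than the 4.8 h of D by the G step. At 25.0 h, Q was made at 0.848 of the rate at which it was used up.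

(The data are simulated from invented constants; scatter was added.)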